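**Retrosynthetic overview**
- The last bond made is N1–C2 of the indoxyl ring. It comes from isomerising 3-[di(indol-3-yl)methyl]anthranil, an isomer of the target whose N–O bond pays for the C–H amination.
- The anthranil forms in the same flask by four-electron reduction of 2,2-di(indol-3-yl)-1-(2-nitrophenyl)ethanone, with the hydroxylamine oxygen closing on the ketone.
- The nitro ketone comes from 2'-nitroacetophenone and two indoles by iodination, Kornblum oxidation and double Friedel–Crafts alkylation.
- Ring order: the benzene ring and both indoles are bought. A transient isoxazole ring forms first and is then traded for the five-membered indoxyl ring, the only built ring that stays.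

**Assumption:** C2 of the target carries two identical indol-3-yl groups, so the molecule has no stereocentre and is achiral. No enantiocontrol is needed or possible.

**Step 1**
Reactants: 1 2'-nitroacetophenone; 2 indole (2.1 equiv)
Product: 6 2,2-di(1H-indol-3-yl)-1-(2-nitrophenyl)ethan-1-one, via iodoketone 3 (not isolated), via 2-nitrophenylglyoxal 4 (not isolated), via mono-indolyl carbinol 5 (not isolated)
Conditions: I2 (0.5 equiv), DMSO, 100 °C, 3 h; then 2 (2.1 equiv), 80 °C, 2 h
Reagents that add atoms: none
Why: Alpha-iodination and Kornblum oxidation turn the methyl ketone into glyoxal 4, and the I2/HI present catalyses a double Friedel–Crafts alkylation of indole C3 at the aldehyde carbon only, a known domino reaction type for aryl methyl ketones that leaves no stereocentre in 6.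

**Step 2**
Reactants: 6 2,2-di(1H-indol-3-yl)-1-(2-nitrophenyl)ethan-1-one
Product: 11 2,2-bis(3'-indolyl)indoxyl, via hydroxylamine 7 (not isolated), via anthranil 8 (not isolated), via alkylidene tautomer 9 (not isolated), via amino azafulvene 10 (not isolated)
Conditions: SnCl2·2H2O (2.1 equiv), EtOAc/EtOH 1:1, 25 °C, 12 h; then CF3CO2H (1.0 equiv), 60 °C, 4 h
Reagents that add atoms: none
Why: Proposed new method: two equivalents of divalent tin take the nitro group down four electrons to hydroxylamine 7, whose oxygen closes on the neighbouring ketone to give anthranil 8 (the known outcome for 2-nitroaryl ketones), an isomer of the target; acid then moves the doubly indolyl-activated methine proton to nitrogen to give the O-vinyl-N-arylhydroxylamine 9, its weak N–O bond ionises under push from the two indoles so that oxygen becomes the C3 ketone and nitrogen leaves as the aniline of azafulvene 10, and 5-exo-trig attack of that aniline on the bis(indolyl) carbon forms the N1–C2 bond and the indoxyl ring, so the N–O bond acts as internal oxidant for a net C(sp3)–H amination driven by loss of the o-quinoid isoxazole and gain of C=O and C–N bonds; solvent adducts of the cation are reversible and drain to the cyclic product; the closest known reaction types are the 3-arylanthranil-to-acridone rearrangement, the isoxazole-to-azirine isomerisation and the umpolung alpha-functionalisation of N-alkoxyenamines; C2 carries two identical indolyl groups, so no stereocentre is created.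

**Compound list**
1 | 2'-nitroacetophenone, 1-(2-nitrophenyl)ethan-1-one | CC(=O)c1ccccc1[N+](=O)[O-] | starting material
2 | indole (1H-indole) | c1ccc2[nH]ccc2c1 | starting material
3 | 2-iodo-1-(2-nitrophenyl)ethan-1-one | O=C(CI)c1ccccc1[N+](=O)[O-] | intermediate
4 | 2-nitrophenylglyoxal, 2-(2-nitrophenyl)-2-oxoacetaldehyde | O=CC(=O)c1ccccc1[N+](=O)[O-] | intermediate
5 | 2-hydroxy-2-(1H-indol-3-yl)-1-(2-nitrophenyl)ethan-1-one (racemic, transient) | O=C(C(O)c1c[nH]c2ccccc12)c1ccccc1[N+](=O)[O-] | intermediate
6 | 2,2-di(1H-indol-3-yl)-1-(2-nitrophenyl)ethan-1-one | O=C(C(c1c[nH]c2ccccc12)c1c[nH]c2ccccc12)c1ccccc1[N+](=O)[O-] | intermediate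
7 | 1-[2-(hydroxyamino)phenyl]-2,2-di(1H-indol-3-yl)ethan-1-one | O=C(C(c1c[nH]c2ccccc12)c1c[nH]c2ccccc12)c1ccccc1NO | intermediate
8 | 3-[di(1H-indol-3-yl)methyl]-2,1-benzisoxazole (anthranil) | c1ccc2noc(C(c3c[nH]c4ccccc34)c3c[nH]c4ccccc34)c2c1 | intermediate
9 | 3-[di(1H-indol-3-yl)methylidene]-1,3-dihydro-2,1-benzisoxazole | C(=C1ONc2ccccc12)(c1c[nH]c2ccccc12)c1c[nH]c2ccccc12 | intermediate
10 | 1-(2-aminophenyl)-2-(1H-indol-3-yl)-2-(3H-indol-3-ylidene)ethan-1-one (alkene geometry undefined, transient) | Nc1ccccc1C(=O)C(c1c[nH]c2ccccc12)=C1C=Nc2ccccc12 | intermediate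
11 | 2,2-bis(3'-indolyl)indoxyl, 2,2-di(1H-indol-3-yl)indolin-3-one (achiral) | O=C1c2ccccc2NC1(c1c[nH]c2ccccc12)c1c[nH]c2ccccc12 | target

**Total step count:** 2. **Longest linear sequence:** 2.

**Steps most likely to fail** (the route has only two steps, so both are ranked and there is no third)

1. Step 2, the proposed new step. There are three risks:
   - Anthranil 8 may resist acid and simply persist.
   - Tin may over-reduce the hydroxylamine to the aniline before oxygen closes on the hindered ketone.
   - Acid may strip an indole by retro-Friedel–Crafts reaction.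

   The fallback uses known chemistry. It sets out from 2 and gives up the late ring closure for the established aerobic oxidative trimerisation of indole (TEMPO in air, a carboxylic acid additive, MeCN, about 60 °C). C3 oxygenation of one indole gives 3H-indol-3-one F1. A second indole adds at its C2 to give 2-(1H-indol-3-yl)indolin-3-one F2. This is dehydrogenated in the same flask to 2-(1H-indol-3-yl)-3H-indol-3-one F3. A third indole then adds to the C=N bond, and the fallback comes back to the route at 11.

2. Step 1. Indole may be iodinated, oxidised or methylthiolated by I2/DMSO. The ortho-nitro ketone may also be slow in the Kornblum stage.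

   The fallback sets out from 1 and separates oxidation from C–C bond formation, so that indole never meets an oxidant. Riley oxidation with SeO2 in aqueous dioxane at reflux gives the isolable hydrate 2,2-dihydroxy-1-(2-nitrophenyl)ethan-1-one F4. In a second, non-oxidising flask, F4 is condensed with 2 (2 equiv) under p-TsOH·H2O (10 mol%) in MeCN at 25 °C, a known acid-catalysed bis-indolylation of arylglyoxals. The fallback comes back to the route at 6.

**Further compounds**
F1 | step 2 | 3H-indol-3-one | O=C1C=Nc2ccccc12
F2 | step 2 | 2-(1H-indol-3-yl)indolin-3-one (racemic) | O=C1c2ccccc2NC1c1c[nH]c2ccccc12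
F3 | step 2 | 2-(1H-indol-3-yl)-3H-indol-3-one | O=C1C(c2c[nH]c3ccccc23)=Nc2ccccc12
F4 | step 1 | 2,2-dihydroxy-1-(2-nitrophenyl)ethan-1-one | O=C(C(O)O)c1ccccc1[N+](=O)[O-]
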